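**In the flask.** A small charge of Q, 1.8 mol% of L, starts the chain. In the proposed steps Q and L give living ends E, E turns L into G, and E can be lost to J.

| setting | violet | teal | amber | Thursday's | Saturday's | Tuesday's |
|---|---|---|---|---|---|---|
| L | 3 M | 2 M | 3 M | 3.0 M | 3.0 M | 3.0 M (fed, over 32.0 min) |
| Q | 1.8 mol% | 1.8 mol% | 0.9 mol% | 1.8 mol% | 1.8 mol% | 1.8 mol% |
| remark | run made earlier | run made earlier | run made earlier | a closed flask charged with all of it at once and left for 40 min | one stirred flow tank at steady state, fed with the mixture as stated, mean residence time 40 min | a stirred flask in which L is dosed at a steady rate over 32.0 min without added volume, worked up at 40 min |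
| time |  |  |  | 40 min |  | 40 min |

| run | time / min | G / % |
|---|---|---|
| violet | 1.50 | 0.8 |
| violet | 5.00 | 7.0 |
| violet | 8.00 | 16.0 |
| violet | 12.0 | 31.1 |
| violet | 20.0 | 59.5 |
| violet | 25.0 | 71.8 |
| teal | 2.50 | 0.6 |
| teal | 8.00 | 8.2 |
| teal | 15.0 | 23.2 |
| teal | 20.0 | 35.6 |
| teal | 30.0 | 57.7 |
| teal | 40.0 | 73.3 |
| amber | 8.00 | 8.7 |
| amber | 15.0 | 25.5 |
| amber | 25.0 | 49.5 |
| amber | 30.0 | 60.5 |
| amber | 40.0 | 75.3 |

(scatter of a reading: 0.3 percentage points)

1. the set-up with the highest amount of G at the outlet or at the end, in percent of the L put in ("none" if the first two lie within 2 percentage points) (Thursday's / Saturday's / Tuesday's / none)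
2. amount of G at the outlet or at the end, in percent of the L put in, Thursday's
3. amount of G at the outlet or at the end, in percent of the L put in, Saturday's
4. amount of G at the outlet or at the end, in percent of the L put in, Tuesday's

- the stated concentrations are those of everything mixed, before any reaction; amounts are the same in each set-up
- the analysis behind the earlier runs scatters by 0.3 percentage points, standard deviation
- steps that have been proposed: E -> J; L + Q -> E + G; L + E -> G + E
- the feed brings no volume worth counting
- the earlier runs were made in a closed, stirred flask

**Count turnovers.** One turnover is a fall of the fraction of L left by a factor of e. Between its last two readings violet gains 0.0724 min⁻¹: call this the turnover rate, a pseudo-first-order constant for L. Violet's first two readings gain 0.0184 min⁻¹, slower, so treat the first minutes as the time in which ends gather.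

**When you come.** My reckoning: in Thursday's closed flask, hold the rate flat from violet's reading at 25.0 min. That leaves 9.52 % of the charge as L and gives 90.5 % G. For Saturday's tank, balance feed against turnover at the same rate, which gives 74.3 %. In Tuesday's flask a dose of L stays 24.0 min on average, and violet at that age gives 69.7 %. Mark both as high: violet's early rate is lower than the turnover rate, and neither vessel holds the full charge of L at once.

**Do not touch.** Charge L at once and keep the flask closed, since Thursday's reckons higher.

**The check.** The forecast gives 90.5 %, 67 % and 65.5 %, its last two lower than mine , and says “Thursday's wins clearly”.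

The flask gives 90.8 % for Thursday's, 65.4 % for Saturday's and 66.4 % for Tuesday's, so Thursday's comes out highest.

    E → J (k = 0.0130 min⁻¹)
    L + Q → E + G (k = 0.00450 L mol⁻¹ min⁻¹)
    L + E → G + E, rate k3*[E]*[L] (k = 8.40 L mol⁻¹ min⁻¹)

**Tank against flask.** Past the point of violet's 25.0 min reading, Thursday's flask ran at 0.0747 min⁻¹, close to the turnover rate of 0.0724 min⁻¹. Saturday's tank, by the same balance on its result, ran at 0.0472 min⁻¹, slower. Thursday's flask ends at 90.8 % G because it is worked up at 40 min: the same flask left until 400 min gives >99.9 %.

Readings and results are calculated with made-up constants; scatter was added.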